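## Retrosynthetic overview

1. The ring D enol ether is unmasked last by dehydroiodination. Ring C (the spiro-tetrahydrofuran), the 9α-O/8β-OAc pair and C13 come from one epoxide-opening/iodo-spiroetherification cascade on a 7β-acetoxy-8α,9α-epoxide that carries ring D as a 2,5-dihydrofuran.
2. The allylic 7β-ol behind that epoxide comes from 1,3-transposition of a tertiary alcohol, made by adding a dihydrofuranyl-ethyl cerium reagent (ring D by enyne metathesis) to a trans-decalin 8-methyl-7-en-9-one.
3. The enone comes from a bicyclic enal by dienolate methylation at C4 (C19 as CHO), hydrogenation of the 5,6-alkene, dehydrogenation and C8 methylation.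
4. The bicyclic enal (ring A closed onto ring B, C10 set) comes from an achiral dione enal by an amine-catalysed reductive aldol desymmetrisation. The dione enal comes from 2-methylcyclohexane-1,3-dione, acrolein and a two-carbon ylide.
5. Ring order: B (the dione) → A → D (made separately) → C.

Convention: positions carry labdane locants (C4 bears C18/C19, C10 the angular methyl, C17 is the methyl on C8, side chain C11–C16); α is the face opposite the C10 methyl, β the same face.

The diamine salt of step 3 and TRIP of step 14 are used as the enantiomers that give the 10S and 13R centres of the target; the sense of induction of each is to be established on the first run.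

## Route

Step 1
Reactants: 1 2-methylcyclohexane-1,3-dione; 2 acrolein
Product: 3 3-(1-methyl-2,6-dioxocyclohexyl)propanal
Conditions: H2O, rt
Reagents that add atoms: none
Why: Michael addition of the acidic 1,3-dione to acrolein; the product is achiral and no stereocentre is formed.

Step 2
Reactants: 3 3-(1-methyl-2,6-dioxocyclohexyl)propanal; 4 (triphenylphosphoranylidene)acetaldehyde
Product: 5 (E)-5-(1-methyl-2,6-dioxocyclohexyl)pent-2-enal
Conditions: toluene, 80 °C
Reagents that add atoms: none
Why: Wittig olefination with a stabilised ylide, which reacts only with the aldehyde (not the hindered ring ketones) and gives the E-enal.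

Step 3
Reactants: 5 (E)-5-(1-methyl-2,6-dioxocyclohexyl)pent-2-enal
Product: 8 bicyclic enal (10S)-10-methyl-9-oxo-octal-4-ene-4-carbaldehyde, via saturated aldehyde 6 (not isolated), via ketol aldehyde 7 (not isolated)
Conditions: Hantzsch ester (1.1 equiv), N1,N1-diethyl-3,3-dimethylbutane-1,2-diamine·TfOH (10 mol %, the enantiomer that delivers 10S), CHCl3, 25 → 45 °C
Reagents that add atoms: none
Why: Proposed new method: the primary amine salt turns the enal into an iminium ion that takes a hydride from the Hantzsch ester at C3, which leaves the enamine of aldehyde 6 directly; before hydrolysis this enamine adds through C4 to one of the two enantiotopic ring carbonyls in a chair-like 6-enolexo aldol transition state in which the protonated tertiary amine hydrogen-bonds to, and so selects, that carbonyl (this sets C10), and loss of water through the iminium/enamine gives enal 8; the closest known reaction types are the Hajos–Parrish/Wieland–Miescher amine-catalysed desymmetrising aldol condensation and amine/Hantzsch-ester reductive Michael cyclisations.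

Step 4
Reactants: 8 bicyclic enal
Product: 9 4α,10β-dimethyl-9-oxo-octal-5-ene-4β-carbaldehyde
Conditions: t-BuOK (1.05 equiv), t-BuOH/THF, −20 °C; MeI, −20 → 0 °C
Reagents that add atoms: iodomethane (CI)
Why: deconjugative α-alkylation of the aldehyde dienolate (C6–H is removed; the vinylogous aldehyde is far more acidic than the C9 ketone, so with one equivalent of base the ketone enolate is not populated), and MeI enters C4 on the α face, anti to the axial C10 methyl, giving 4α-Me/4β-CHO.

Step 5
Reactants: 9 4α,10β-dimethyl-9-oxo-octal-5-ene-4β-carbaldehyde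
Product: 10 4α,10β-dimethyl-9-oxo-5α-decalin-4β-carbaldehyde
Conditions: H2 (5 bar), Pd/C, EtOAc, rt
Reagents that add atoms: none
Why: heterogeneous hydrogenation from the α face, because the β face of the 5,6-alkene is screened by the axial C10 methyl and the axial 4β-formyl group; this sets 5α-H (trans-decalin).

Step 6
Reactants: 10 4α,10β-dimethyl-9-oxo-5α-decalin-4β-carbaldehyde
Product: 11 4α,10β-dimethyl-9-oxo-5α-octal-7-ene-4β-carbaldehyde
Conditions: IBX (1.5 equiv), DMSO, 65 °C
Reagents that add atoms: none
Why: IBX α,β-dehydrogenation of the ketone; only C8 can enolise (C10 is quaternary) and the aldehyde has no α-hydrogen.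

Step 7
Reactants: 11 4α,10β-dimethyl-9-oxo-5α-octal-7-ene-4β-carbaldehyde
Product: 12 4β-(hydroxymethyl)-4α,10β-dimethyl-5α-octal-7-en-9-one
Conditions: NaBH4 (0.3 equiv), EtOH/CH2Cl2, −78 °C
Reagents that add atoms: none
Why: chemoselective borohydride reduction of the aldehyde at low temperature in the presence of the hindered conjugated ketone.

Step 8
Reactants: 12 4β-(hydroxymethyl)-4α,10β-dimethyl-5α-octal-7-en-9-one
Product: 14 4β-(hydroxymethyl)-4α,8,10β-trimethyl-5α-octal-7-en-9-one, via deconjugated methyl ketone 13 (not isolated)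
Conditions: LDA (2.2 equiv), THF/DMPU, −78 → −40 °C; MeI (1.1 equiv); then MeOH, DBU (0.2 equiv), rt
Reagents that add atoms: iodomethane (CI)
Why: with no α′-hydrogen, LDA removes C6–H to give the extended enolate (the second equivalent makes the alkoxide), which is C-methylated at C8 (α-alkylation of a dienolate); methoxide/DBU then returns the double bond to conjugation, so C8 ends sp2 and carries no stereocentre.

Step 9
Reactants: 15 allyl propargyl ether
Product: 16 3-vinyl-2,5-dihydrofuran
Conditions: first-generation Grubbs catalyst RuCl2(PCy3)2(=CHPh) (3 mol %), ethylene (1 atm), CH2Cl2, rt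
Reagents that add atoms: none
Why: ring-closing enyne metathesis forms the 2,5-dihydrofuran (ring D) and the 3-vinyl group; ethylene keeps the ruthenium methylidene turning over.

Step 10
Reactants: 16 3-vinyl-2,5-dihydrofuran
Product: 18 3-(2-iodoethyl)-2,5-dihydrofuran, via alkylzirconocene chloride 17 (not isolated)
Conditions: Cp2Zr(H)Cl (1.1 equiv), THF, rt; then I2, 0 °C
Reagents that add atoms: iodine (II)
Why: hydrozirconation puts zirconium on the terminal carbon of the unhindered vinyl group only (the trisubstituted ring alkene is inert), and iodinolysis of the C–Zr bond gives the primary iodide.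

Step 11
Reactants: 14 4β-(hydroxymethyl)-4α,8,10β-trimethyl-5α-octal-7-en-9-one; 18 3-(2-iodoethyl)-2,5-dihydrofuran
Product: 21 tertiary allylic alcohol 15,16-epoxy-9-epi-labda-7,13-diene-9β,19-diol, via organolithium 19 (not isolated), via organocerium 20 (not isolated)
Conditions: 18 (2.5 equiv), t-BuLi (5 equiv), Et2O, −78 °C; CeCl3, THF, −78 °C; then 14, −78 °C
Reagents that add atoms: none
Why: iodine–lithium exchange and transmetalation give a non-basic organocerium that adds 1,2 to the hindered enone (Imamoto-type addition) from the α face, anti to the axial C10 methyl (9β-OH expected); this C9 centre is only relayed to C7 in step 12 and then erased.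

Step 12
Reactants: 21 tertiary allylic alcohol
Product: 22 15,16-epoxylabda-8,13-diene-7β,19-diol
Conditions: Ph3SiOReO3 (5 mol %), Et2O, −20 → 0 °C
Reagents that add atoms: none
Why: perrhenate-catalysed 1,3-transposition of the allylic alcohol ([3,3] shift of the perrhenate ester) is suprafacial, so the 9β-oxygen arrives as 7β-OH; it is driven by forming the tetrasubstituted 8,9-alkene and relieving strain at C9.

Step 13
Reactants: 22 15,16-epoxylabda-8,13-diene-7β,19-diol
Product: 23 7β,19-diacetoxy-15,16-epoxylabda-8,13-diene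
Conditions: Ac2O, pyridine, DMAP (cat.), CH2Cl2, rt
Reagents that add atoms: acetic anhydride (CC(=O)OC(C)=O)
Why: DMAP-catalysed acetylation of the primary and the secondary allylic alcohol; the 19-acetate is final and the 7β-acetate is the future C8 acetate.

Step 14
Reactants: 23 7β,19-diacetoxy-15,16-epoxylabda-8,13-diene
Product: 27 8β,19-diacetoxy-14-iodo-9α,13:15,16-diepoxylabdan-7β-ol, via epoxide 24 (not isolated), via dioxolanium alcohol 25 (not isolated), via dioxolanium iodo ether 26 (not isolated)
Conditions: DMDO, acetone, −20 °C; evaporate; TRIP (10 mol %, its enantiomer chosen for the C13 configuration of 27), Ph3P=S (10 mol %), NIS (1.2 equiv), CH2Cl2, −40 °C; then aq NaHCO3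
Reagents that add atoms: dimethyldioxirane (CC1(C)OO1); N-iodosuccinimide (O=C1CCC(=O)N1I); water (O)
Why: Proposed new method: DMDO epoxidises the electron-rich tetrasubstituted 8,9-alkene from the α face (anti to the C10 methyl and the 7β-acetate; the bis-allylic-ether alkene of ring D is deactivated); the phosphoric acid then triggers backside attack of the trans 7β-acetate carbonyl on C8, giving the 7β,8β-dioxolanium ion and freeing the axial 9α-OH (inversion at C8 sets 8β-O/8α-Me, retention at C9 keeps 9α-O); the chiral phosphate–iodiranium ion pair, with Ph3P=S as iodine shuttle, lets this tertiary alcohol close the spiro-tetrahydrofuran by anti 5-exo attack on C13, the catalyst choosing the alkene face and hence C13, and bicarbonate hydrolysis of the dioxolanium gives the axial 8β-acetate and the equatorial 7β-alcohol; the closest known reaction types are acetoxonium opening of trans-2-acetoxy epoxides and Lewis base/chiral phosphoric acid co-catalysed halocycloetherification.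

Step 15
Reactants: 27 8β,19-diacetoxy-14-iodo-9α,13:15,16-diepoxylabdan-7β-ol
Product: 28 8β,19-diacetoxy-14-iodo-9α,13:15,16-diepoxylabdan-7-one
Conditions: DMP, NaHCO3, CH2Cl2, 0 °C
Reagents that add atoms: none
Why: Dess–Martin oxidation of the equatorial secondary 7β-alcohol to the ketone, run at once and under buffered conditions so that the tertiary acetate does not migrate to O7; iodide, acetates and ethers are inert.

Step 16
Reactants: 28 8β,19-diacetoxy-14-iodo-9α,13:15,16-diepoxylabdan-7-one
Product: 29 (13R)-8β,19-diacetoxy-9α,13:15,16-diepoxylabd-14-en-7-one (CNP0351241.1)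
Conditions: DBU (5 equiv), toluene, 90 °C
Reagents that add atoms: none
Why: E2 dehydroiodination; the only β-hydrogens are on C15 (C13 is quaternary) and one is anti to the C14 iodide, so the 14,15-enol ether forms, and the basic medium protects the acid-labile spiro enol ether.

## Compound list

1 | 2-methylcyclohexane-1,3-dione | CC1C(=O)CCCC1=O | starting material
2 | acrolein | C=CC=O | starting material
3 | 3-(1-methyl-2,6-dioxocyclohexyl)propanal | CC1(CCC=O)C(=O)CCCC1=O | intermediate
4 | (triphenylphosphoranylidene)acetaldehyde | O=CC=P(c1ccccc1)(c1ccccc1)c1ccccc1 | starting material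
5 | (E)-5-(1-methyl-2,6-dioxocyclohexyl)pent-2-enal | CC1(CC/C=C/C=O)C(=O)CCCC1=O | intermediate
6 | 5-(1-methyl-2,6-dioxocyclohexyl)pentanal (not isolated; reacts as its enamine) | CC1(CCCCC=O)C(=O)CCCC1=O | intermediate
7 | ketol aldehyde: 5-hydroxy-10-methyl-9-oxodecalin-4-carbaldehyde, 10S, C4 and C5 unassigned (not isolated) | O=CC1CCC[C@]2(C)C(=O)CCCC12O | intermediate
8 | bicyclic enal: (10S)-10-methyl-9-oxo-octal-4-ene-4-carbaldehyde (C4=C5, ring B ketone at C9) | O=CC1=C2CCCC(=O)[C@@]2(C)CCC1 | intermediate
9 | 4α,10β-dimethyl-9-oxo-octal-5-ene-4β-carbaldehyde | O=C[C@@]1(C)CCC[C@@]2(C)C1=CCCC2=O | intermediate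
10 | 4α,10β-dimethyl-9-oxo-5α-decalin-4β-carbaldehyde (trans-fused) | O=C[C@@]1(C)CCC[C@@]2(C)[C@H]1CCCC2=O | intermediate
11 | 4α,10β-dimethyl-9-oxo-5α-octal-7-ene-4β-carbaldehyde | O=C[C@@]1(C)CCC[C@@]2(C)[C@H]1CC=CC2=O | intermediate
12 | 4β-(hydroxymethyl)-4α,10β-dimethyl-5α-octal-7-en-9-one | OC[C@@]1(C)CCC[C@@]2(C)[C@H]1CC=CC2=O | intermediate
13 | 4β-(hydroxymethyl)-4α,8,10β-trimethyl-5α-octal-6-en-9-one, C8 epimers (not isolated) | OC[C@@]1(C)CCC[C@@]2(C)[C@H]1C=CC(C)C2=O | intermediate
14 | 4β-(hydroxymethyl)-4α,8,10β-trimethyl-5α-octal-7-en-9-one | OC[C@@]1(C)CCC[C@@]2(C)[C@H]1CC=C(C)C2=O | intermediate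
15 | allyl propargyl ether (3-(prop-2-yn-1-yloxy)prop-1-ene) | C=CCOCC#C | starting material
16 | 3-vinyl-2,5-dihydrofuran | C=CC1=CCOC1 | intermediate
17 | chlorobis(cyclopentadienyl)[2-(2,5-dihydrofuran-3-yl)ethyl]zirconium (not isolated) | Cl[Zr](CCC1=CCOC1)(C1C=CC=C1)C1C=CC=C1 | intermediate
18 | 3-(2-iodoethyl)-2,5-dihydrofuran | ICCC1=CCOC1 | intermediate
19 | [2-(2,5-dihydrofuran-3-yl)ethyl]lithium (not isolated) | [Li]CCC1=CCOC1 | intermediate
20 | dichloro[2-(2,5-dihydrofuran-3-yl)ethyl]cerium (not isolated) | Cl[Ce](Cl)CCC1=CCOC1 | intermediate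
21 | 15,16-epoxy-9-epi-labda-7,13-diene-9β,19-diol (9β-OH, side chain 9α; expected major epimer) | OC[C@@]1(C)CCC[C@@]2(C)[C@H]1CC=C(C)[C@@]2(O)CCC1=CCOC1 | intermediate
22 | 15,16-epoxylabda-8,13-diene-7β,19-diol | OC[C@@]1(C)CCC[C@@]2(C)[C@H]1C[C@H](O)C(C)=C2CCC1=CCOC1 | intermediate
23 | 7β,19-diacetoxy-15,16-epoxylabda-8,13-diene | CC(=O)OC[C@@]1(C)CCC[C@@]2(C)[C@H]1C[C@H](OC(C)=O)C(C)=C2CCC1=CCOC1 | intermediate
24 | 7β,19-diacetoxy-8α,9α:15,16-diepoxylabd-13-ene (not isolated) | CC(=O)OC[C@@]1(C)CCC[C@@]2(C)[C@H]1C[C@H](OC(C)=O)[C@@]3(C)O[C@@]23CCC1=CCOC1 | intermediate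
25 | 19-acetoxy-9α-hydroxy-15,16-epoxylabd-13-ene 7β,8β-(2-methyl-1,3-dioxolan-2-ylium) ion (not isolated) | CC(=O)OC[C@@]1(C)CCC[C@@]2(C)[C@H]1C[C@@H]3O[C+](C)O[C@]3(C)[C@]2(O)CCC1=CCOC1 | intermediate
26 | 19-acetoxy-14-iodo-9α,13:15,16-diepoxylabdane 7β,8β-(2-methyl-1,3-dioxolan-2-ylium) ion (not isolated) | CC(=O)OC[C@@]1(C)CCC[C@@]2(C)[C@H]1C[C@@H]3O[C+](C)O[C@]3(C)[C@]21CC[C@]2([C@@H](I)COC2)O1 | intermediate
27 | 8β,19-diacetoxy-14-iodo-9α,13:15,16-diepoxylabdan-7β-ol (iodide trans to O9; spiro centre C13 as in 29) | CC(=O)OC[C@@]1(C)CCC[C@@]2(C)[C@H]1C[C@H](O)[C@](C)(OC(C)=O)[C@]21CC[C@]2([C@@H](I)COC2)O1 | intermediate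
28 | 8β,19-diacetoxy-14-iodo-9α,13:15,16-diepoxylabdan-7-one | CC(=O)OC[C@@]1(C)CCC[C@@]2(C)[C@H]1CC(=O)[C@](C)(OC(C)=O)[C@]21CC[C@]2([C@@H](I)COC2)O1 | intermediate
29 | (4S,5S,8R,9S,10S,13R)-8β,19-diacetoxy-9α,13:15,16-diepoxylabd-14-en-7-one (CNP0351241.1) | CC(=O)OC[C@@]1(C)CCC[C@@]2(C)[C@H]1CC(=O)[C@](C)(OC(C)=O)[C@]21CC[C@]2(C=COC2)O1 | target

## Step count and risks

Total steps: 16. Longest linear sequence: 14 (steps 1–8 and 11–16; steps 9–10 make the side-chain fragment).

The three steps most likely to fail:

Step 3 (new organocascade; enantioselectivity and the interception of the enamine are unproven). Fallback from 5, back at 8: hydrogenate the enal C=C of 5 (H2, Pd/C, EtOAc) and isolate saturated aldehyde 6. Cyclise 6 with proline (30 mol %, of the enantiomeric series that gives the 10S product) in DMSO, a Hajos–Parrish-type enamine aldol run in the 6-enolexo mode, to ketol 7. Dehydrate 7 with TsOH in warm toluene to 8. This sequence forms no compound outside the list (F0).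

Step 12 (the C7 configuration programs the epoxide face and hence C8 and C9; ionisation could scramble it). Fallback from 21, back at 22: Babler–Dauben oxidative transposition with pyridinium chlorochromate (C5H5NH)[CrO3Cl] buffered with NaOAc in CH2Cl2 also oxidises the primary alcohol and gives 15,16-epoxy-7-oxolabda-8,13-dien-19-al F1. Luche reduction (NaBH4, CeCl3·7H2O, MeOH, −78 °C) then reduces the aldehyde and delivers hydride axially from the α face to C7, giving 22.

Step 14 (new cascade; catalyst control of C13 and the direction of dioxolanium hydrolysis are unproven). Fallback from 23, back at 27: epoxidise with mCPBA/NaHCO3 and isolate epoxide 24. Open it with BF3·OEt2 in CH2Cl2 followed by water, through the same acetoxonium ion, to 8β,19-diacetoxy-15,16-epoxylabd-13-ene-7β,9α-diol F2. Cyclise F2 with NIS/NaHCO3 in MeCN without a chiral catalyst; this gives 27 together with the 13,14-diepi diastereomer of 27 F3, which is removed by chromatography.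

Further compounds

F0 | step 3 | none | none
F1 | step 12 | 15,16-epoxy-7-oxolabda-8,13-dien-19-al | O=C[C@@]1(C)CCC[C@@]2(C)[C@H]1CC(=O)C(C)=C2CCC1=CCOC1
F2 | step 14 | 8β,19-diacetoxy-15,16-epoxylabd-13-ene-7β,9α-diol | CC(=O)OC[C@@]1(C)CCC[C@@]2(C)[C@H]1C[C@H](O)[C@](C)(OC(C)=O)[C@]2(O)CCC1=CCOC1
F3 | step 14 | 13,14-diepi diastereomer of 27 (8β,19-diacetoxy-14-iodo-9α,13:15,16-diepoxy-13,14-diepi-labdan-7β-ol) | CC(=O)OC[C@@]1(C)CCC[C@@]2(C)[C@H]1C[C@H](O)[C@](C)(OC(C)=O)[C@]21CC[C@@]2([C@H](I)COC2)O1
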